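**Strategy.** The dibenzylbutane core is cut at C8–C8', the bond between the two methyl-bearing carbons that link the benzyl arms of ring A (guaiacyl) and ring B (syringyl). Because methyls C9 and C9' stand 1,4 to each other across this bond, they are read as reduced carboxyl carbons of a 2,3-dibenzylsuccinate. In one operation the enolate of an Evans imide carrying ring A displaces, with inversion, the triflate of an (R)-aryllactate that already carries ring B and the complete threo 8''-O-4' arm with ring C: the auxiliary sets C8, the inversion sets C8'. Both carbonyls are then taken down to methyl.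

Key step: step 9

Remark: locants C7–C9 belong to the propyl unit on ring A, C7'–C9' to that on ring B, C7''–C9'' to that on ring C; 1-(benzyloxy)-4-bromo-2-methoxybenzene is taken as a purchasable building block.
Abbreviation used in names: SC = (1S,2S)-1-[4-(benzyloxy)-3-methoxyphenyl]-1-[(tert-butyldimethylsilyl)oxy]propan-2-yl, bound through its C2 to the ring B oxygen.

**Step 1**
Reactants: 1 3-(4-hydroxy-3-methoxyphenyl)propanoic acid
Product: 2 3-[4-(benzyloxy)-3-methoxyphenyl]propanoic acid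
Conditions: BnBr, NaOH, EtOH/H2O, reflux; then aq. HCl
Reagents that add atoms: benzyl bromide, BrCc1ccccc1
Why: Williamson ether synthesis on the phenoxide, any benzyl ester formed at the carboxylate being saponified in the same alkaline medium.

**Step 2**
Reactants: 2 3-[4-(benzyloxy)-3-methoxyphenyl]propanoic acid; 3 (R)-4-benzyl-1,3-oxazolidin-2-one
Product: 5 (4R)-4-benzyl-3-{3-[4-(benzyloxy)-3-methoxyphenyl]propanoyl}-1,3-oxazolidin-2-one, via mixed pivalic anhydride 4 (not isolated)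
Conditions: t-BuCOCl, Et3N, THF, −20 °C; then 3, LiCl, −20 °C to rt
Reagents that add atoms: none
Why: N-acylation of the oxazolidinone through the mixed anhydride (standard Evans imide formation), the hindered pivaloyl carbonyl directing attack to the wanted acyl group.

**Step 3**
Reactants: 6 4-bromo-2,6-dimethoxyphenol; 7 methyl (R)-lactate
Product: 8 methyl (2S)-2-(4-bromo-2,6-dimethoxyphenoxy)propanoate
Conditions: PPh3, DIAD, THF, 0 °C to rt
Reagents that add atoms: none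
Why: Mitsunobu etherification in which the acidic phenol displaces the activated lactate hydroxyl with inversion, so that (R) becomes (S) at the future C8''.

**Step 4**
Reactants: 8 methyl (2S)-2-(4-bromo-2,6-dimethoxyphenoxy)propanoate
Product: 9 (2S)-2-(4-bromo-2,6-dimethoxyphenoxy)propanal
Conditions: i-Bu2AlH (1.1 equiv), CH2Cl2, −78 °C; aq. potassium sodium tartrate; used at once
Reagents that add atoms: none
Why: partial hydride reduction of an α-alkoxy ester, whose aluminium hemiacetal is stable at −78 °C and releases the aldehyde only on work-up without touching the stereocenter.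

**Step 5**
Reactants: 9 (2S)-2-(4-bromo-2,6-dimethoxyphenoxy)propanal; 10 1-(benzyloxy)-4-bromo-2-methoxybenzene
Product: 12 (1S,2S)-1-[4-(benzyloxy)-3-methoxyphenyl]-2-(4-bromo-2,6-dimethoxyphenoxy)propan-1-ol, via aryl Grignard reagent 11 (not isolated)
Conditions: 10, Mg, THF, rt; then 9, MgBr2·OEt2, CH2Cl2, −78 °C; aq. NH4Cl
Reagents that add atoms: none
Why: Cram-chelate controlled Grignard addition in which magnesium bridges the aldehyde and aryloxy oxygens and the aryl group enters on the face of the C8'' hydrogen, which should set C7'' as S and give the threo alcohol.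

**Step 6**
Reactants: 12 (1S,2S)-1-[4-(benzyloxy)-3-methoxyphenyl]-2-(4-bromo-2,6-dimethoxyphenoxy)propan-1-ol
Product: 13 tert-butyl{(1S,2S)-1-[4-(benzyloxy)-3-methoxyphenyl]-2-(4-bromo-2,6-dimethoxyphenoxy)propoxy}dimethylsilane
Conditions: t-BuMe2SiOTf, 2,6-lutidine, CH2Cl2, 0 °C
Reagents that add atoms: tert-butyldimethylsilyl triflate, CC(C)(C)[Si](C)(C)OS(=O)(=O)C(F)(F)F
Why: O-silylation under non-acidic conditions protects the ionisable benzylic alcohol for the organometallic, triflation and hydride steps that follow.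

**Step 7**
Reactants: 13 tert-butyl{(1S,2S)-1-[4-(benzyloxy)-3-methoxyphenyl]-2-(4-bromo-2,6-dimethoxyphenoxy)propoxy}dimethylsilane; 14 methyl (2R)-oxirane-2-carboxylate
Product: 16 methyl (2R)-2-hydroxy-3-[3,5-dimethoxy-4-(SC-oxy)phenyl]propanoate, via aryl Grignard reagent 15 (not isolated)
Conditions: Mg, THF, 50 °C; then CuI (10 mol %), 14 (1.5 equiv), THF, −40 to −20 °C; aq. NH4Cl
Reagents that add atoms: none
Why: copper-catalysed epoxide opening by the arylmagnesium at the unsubstituted C3 of the glycidate, faster than ester addition at low temperature, gives the α-hydroxy ester with the (R) carbinol carbon untouched.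

**Step 8**
Reactants: 16 methyl (2R)-2-hydroxy-3-[3,5-dimethoxy-4-(SC-oxy)phenyl]propanoate
Product: 17 methyl (2R)-3-[3,5-dimethoxy-4-(SC-oxy)phenyl]-2-[(trifluoromethanesulfonyl)oxy]propanoate
Conditions: Tf2O, 2,6-lutidine, CH2Cl2, −78 to −20 °C; short silica plug; used at once
Reagents that add atoms: triflic anhydride, O=S(=O)(OS(=O)(=O)C(F)(F)F)C(F)(F)F
Why: O-sulfonylation with retention at carbon, the α-ester group suppressing ionisation so that the secondary triflate can be handled briefly.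

**Step 9**
Reactants: 5 (4R)-4-benzyl-3-{3-[4-(benzyloxy)-3-methoxyphenyl]propanoyl}-1,3-oxazolidin-2-one; 17 methyl (2R)-3-[3,5-dimethoxy-4-(SC-oxy)phenyl]-2-[(trifluoromethanesulfonyl)oxy]propanoate
Product: 19 methyl (2R,3S)-3-{[(4R)-4-benzyl-2-oxo-1,3-oxazolidin-3-yl]carbonyl}-4-[4-(benzyloxy)-3-methoxyphenyl]-2-{[3,5-dimethoxy-4-(SC-oxy)phenyl]methyl}butanoate, via sodium Z-enolate 18 (not isolated)
Conditions: 5 (1.7 equiv), NaN(SiMe3)2, THF, −78 °C; then 17 (1 equiv), −78 to −40 °C; aq. NH4Cl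
Reagents that add atoms: none
Why: NaN(SiMe3)2 gives the sodium-chelated Z-enolate 18, whose α-carbon attacks the secondary carbon of triflate 17 in an SN2 C-alkylation with loss of triflate, the closest known reaction type being the Evans asymmetric alkylation as applied to α-triflyloxy esters for 2,3-disubstituted succinates. No ring is closed. C8 is controlled by the auxiliary, since the C4 benzyl group of the (R)-oxazolidinone shields one face of the chelated Z-enolate and the electrophile enters from the other, giving 8S. C8' is controlled by the triflate, since backside attack inverts the (R) carbinol carbon that came from the glycidate and gives 8'R (the letter stays R only because the CIP ranking changes). The step needs substitution to beat E2 elimination to the cinnamate and proton transfer to the enolate; the high SN2 reactivity of α-carbonyl triflates at −78 °C, the modest basicity of the imide enolate and addition of 17 to excess 18 should secure this.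

**Step 10**
Reactants: 19 methyl (2R,3S)-3-{[(4R)-4-benzyl-2-oxo-1,3-oxazolidin-3-yl]carbonyl}-4-[4-(benzyloxy)-3-methoxyphenyl]-2-{[3,5-dimethoxy-4-(SC-oxy)phenyl]methyl}butanoate
Product: 20 (2S,3R)-2-{[4-(benzyloxy)-3-methoxyphenyl]methyl}-3-{[3,5-dimethoxy-4-(SC-oxy)phenyl]methyl}butane-1,4-diol
Conditions: LiBH4, MeOH, THF, 0 °C to rt
Reagents that add atoms: none
Why: borohydride reduction cleaves the exocyclic imide carbonyl and reduces the methyl ester to the 1,4-diol without touching C8 or C8', releasing the auxiliary.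

**Step 11**
Reactants: 20 (2S,3R)-2-{[4-(benzyloxy)-3-methoxyphenyl]methyl}-3-{[3,5-dimethoxy-4-(SC-oxy)phenyl]methyl}butane-1,4-diol
Product: 21 (2S,3R)-2-{[4-(benzyloxy)-3-methoxyphenyl]methyl}-3-{[3,5-dimethoxy-4-(SC-oxy)phenyl]methyl}butane-1,4-diyl dimethanesulfonate
Conditions: MsCl (3 equiv), Et3N (4 equiv), CH2Cl2, −10 °C, short reaction time
Reagents that add atoms: methanesulfonyl chloride, CS(=O)(=O)Cl
Why: fast sulfene-type mesylation of both primary alcohols, which should outrun cyclisation of the monomesylate to a tetrahydrofuran.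

**Step 12**
Reactants: 21 (2S,3R)-2-{[4-(benzyloxy)-3-methoxyphenyl]methyl}-3-{[3,5-dimethoxy-4-(SC-oxy)phenyl]methyl}butane-1,4-diyl dimethanesulfonate
Product: 22 5-{(2R,3S)-4-[4-(benzyloxy)-3-methoxyphenyl]-2,3-dimethylbutyl}-1,3-dimethoxy-2-(SC-oxy)benzene
Conditions: LiEt3BH, THF, 0 °C to rt
Reagents that add atoms: none
Why: SN2 hydride displacement of both primary mesylates turns C9 and C9' into methyl groups without involving the stereocenters, silyl and benzyl ethers being inert.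

**Step 13**
Reactants: 22 5-{(2R,3S)-4-[4-(benzyloxy)-3-methoxyphenyl]-2,3-dimethylbutyl}-1,3-dimethoxy-2-(SC-oxy)benzene
Product: 23 (1S,2S)-1-[4-(benzyloxy)-3-methoxyphenyl]-2-[4-{(2R,3S)-4-[4-(benzyloxy)-3-methoxyphenyl]-2,3-dimethylbutyl}-2,6-dimethoxyphenoxy]propan-1-ol
Conditions: Bu4NF, AcOH, THF, rt
Reagents that add atoms: none
Why: fluoride-induced cleavage of the Si–O bond (desilylation) under buffered conditions frees the C7'' alcohol.

**Step 14**
Reactants: 23 (1S,2S)-1-[4-(benzyloxy)-3-methoxyphenyl]-2-[4-{(2R,3S)-4-[4-(benzyloxy)-3-methoxyphenyl]-2,3-dimethylbutyl}-2,6-dimethoxyphenoxy]propan-1-ol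
Product: 24 (+)-(7''S,8S,8'R,8''S)-4,4''-dihydroxy-3,3',3'',5'-tetramethoxy-4',8''-oxy-8,8'-sesquineolignan-7''-ol
Conditions: H2 (1 atm), Pd/C, EtOAc, rt; stopped at complete debenzylation
Reagents that add atoms: none
Why: catalytic hydrogenolysis of the two phenolic benzyl ethers, which under neutral conditions are cleaved much faster than the benzylic C7''–OH bond.

**Compound list**
1 | 3-(4-hydroxy-3-methoxyphenyl)propanoic acid | COc1cc(CCC(=O)O)ccc1O | starting material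
2 | 3-[4-(benzyloxy)-3-methoxyphenyl]propanoic acid | COc1cc(CCC(=O)O)ccc1OCc1ccccc1 | intermediate
3 | (R)-4-benzyl-1,3-oxazolidin-2-one | O=C1N[C@H](Cc2ccccc2)CO1 | starting material
4 | mixed pivalic anhydride of 2 | COc1cc(CCC(=O)OC(=O)C(C)(C)C)ccc1OCc1ccccc1 | intermediate (not isolated)
5 | (4R)-4-benzyl-3-{3-[4-(benzyloxy)-3-methoxyphenyl]propanoyl}-1,3-oxazolidin-2-one | COc1cc(CCC(=O)N2[C@H](Cc3ccccc3)COC2=O)ccc1OCc1ccccc1 | intermediate
6 | 4-bromo-2,6-dimethoxyphenol | COc1cc(Br)cc(OC)c1O | starting material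
7 | methyl (R)-lactate | C[C@@H](O)C(=O)OC | starting material
8 | methyl (2S)-2-(4-bromo-2,6-dimethoxyphenoxy)propanoate | C[C@H](Oc1c(OC)cc(Br)cc1OC)C(=O)OC | intermediate
9 | (2S)-2-(4-bromo-2,6-dimethoxyphenoxy)propanal | C[C@H](Oc1c(OC)cc(Br)cc1OC)C=O | intermediate
10 | 1-(benzyloxy)-4-bromo-2-methoxybenzene | COc1cc(Br)ccc1OCc1ccccc1 | starting material
11 | [4-(benzyloxy)-3-methoxyphenyl]magnesium bromide | COc1cc([Mg]Br)ccc1OCc1ccccc1 | intermediate (not isolated)
12 | (1S,2S)-1-[4-(benzyloxy)-3-methoxyphenyl]-2-(4-bromo-2,6-dimethoxyphenoxy)propan-1-ol | COc1cc(Br)cc(OC)c1O[C@@H](C)[C@@H](O)c1ccc(OCc2ccccc2)c(OC)c1 | intermediate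
13 | tert-butyl{(1S,2S)-1-[4-(benzyloxy)-3-methoxyphenyl]-2-(4-bromo-2,6-dimethoxyphenoxy)propoxy}dimethylsilane | COc1cc(Br)cc(OC)c1O[C@@H](C)[C@@H](O[Si](C)(C)C(C)(C)C)c1ccc(OCc2ccccc2)c(OC)c1 | intermediate
14 | methyl (2R)-oxirane-2-carboxylate | COC(=O)[C@H]1CO1 | starting material
15 | [3,5-dimethoxy-4-(SC-oxy)phenyl]magnesium bromide | COc1cc([Mg]Br)cc(OC)c1O[C@@H](C)[C@@H](O[Si](C)(C)C(C)(C)C)c1ccc(OCc2ccccc2)c(OC)c1 | intermediate (not isolated)
16 | methyl (2R)-2-hydroxy-3-[3,5-dimethoxy-4-(SC-oxy)phenyl]propanoate | COC(=O)[C@H](O)Cc1cc(OC)c(O[C@@H](C)[C@@H](O[Si](C)(C)C(C)(C)C)c2ccc(OCc3ccccc3)c(OC)c2)c(OC)c1 | intermediate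
17 | methyl (2R)-3-[3,5-dimethoxy-4-(SC-oxy)phenyl]-2-[(trifluoromethanesulfonyl)oxy]propanoate | COC(=O)[C@H](OS(=O)(=O)C(F)(F)F)Cc1cc(OC)c(O[C@@H](C)[C@@H](O[Si](C)(C)C(C)(C)C)c2ccc(OCc3ccccc3)c(OC)c2)c(OC)c1 | intermediate
18 | sodium Z-enolate of imide 5 | COc1cc(C/C=C(\[O-])N2[C@H](Cc3ccccc3)COC2=O)ccc1OCc1ccccc1.[Na+] | intermediate (not isolated)
19 | methyl (2R,3S)-3-{[(4R)-4-benzyl-2-oxo-1,3-oxazolidin-3-yl]carbonyl}-4-[4-(benzyloxy)-3-methoxyphenyl]-2-{[3,5-dimethoxy-4-(SC-oxy)phenyl]methyl}butanoate | COc1cc(C[C@H](C(=O)N2[C@H](Cc3ccccc3)COC2=O)[C@H](C(=O)OC)Cc2cc(OC)c(O[C@@H](C)[C@@H](O[Si](C)(C)C(C)(C)C)c3ccc(OCc4ccccc4)c(OC)c3)c(OC)c2)ccc1OCc1ccccc1 | intermediate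
20 | (2S,3R)-2-{[4-(benzyloxy)-3-methoxyphenyl]methyl}-3-{[3,5-dimethoxy-4-(SC-oxy)phenyl]methyl}butane-1,4-diol | COc1cc(C[C@H](CO)[C@H](CO)Cc2cc(OC)c(O[C@@H](C)[C@@H](O[Si](C)(C)C(C)(C)C)c3ccc(OCc4ccccc4)c(OC)c3)c(OC)c2)ccc1OCc1ccccc1 | intermediate
21 | 1,4-dimethanesulfonate of diol 20 | COc1cc(C[C@H](COS(C)(=O)=O)[C@H](COS(C)(=O)=O)Cc2cc(OC)c(O[C@@H](C)[C@@H](O[Si](C)(C)C(C)(C)C)c3ccc(OCc4ccccc4)c(OC)c3)c(OC)c2)ccc1OCc1ccccc1 | intermediate
22 | 5-{(2R,3S)-4-[4-(benzyloxy)-3-methoxyphenyl]-2,3-dimethylbutyl}-1,3-dimethoxy-2-(SC-oxy)benzene | COc1cc(C[C@H](C)[C@H](C)Cc2cc(OC)c(O[C@@H](C)[C@@H](O[Si](C)(C)C(C)(C)C)c3ccc(OCc4ccccc4)c(OC)c3)c(OC)c2)ccc1OCc1ccccc1 | intermediate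
23 | (1S,2S)-1-[4-(benzyloxy)-3-methoxyphenyl]-2-[4-{(2R,3S)-4-[4-(benzyloxy)-3-methoxyphenyl]-2,3-dimethylbutyl}-2,6-dimethoxyphenoxy]propan-1-ol | COc1cc(C[C@H](C)[C@H](C)Cc2cc(OC)c(O[C@@H](C)[C@@H](O)c3ccc(OCc4ccccc4)c(OC)c3)c(OC)c2)ccc1OCc1ccccc1 | intermediate
24 | (+)-(7''S,8S,8'R,8''S)-4,4''-dihydroxy-3,3',3'',5'-tetramethoxy-4',8''-oxy-8,8'-sesquineolignan-7''-ol | COc1cc(C[C@H](C)[C@H](C)Cc2cc(OC)c(O[C@@H](C)[C@@H](O)c3ccc(O)c(OC)c3)c(OC)c2)ccc1O | target

**Step count.** 14 steps in total; longest linear sequence 12 steps (6 to 24, steps 3–14).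

**Steps most likely to fail**

1. Step 9. Base-induced elimination of triflic acid from 17, or proton transfer from it to the enolate, may outrun substitution; the auxiliary and the triflate stereocenter may also act as a mismatched pair and erode facial selectivity at C8. The fallback sets out from 13 and 2 and returns at 20; it makes the same C8–C8' bond by an ester-tethered Ireland–Claisen rearrangement.
   - Grignard reagent 15 from 13 is allylated (allyl bromide, CuI cat., THF) to the allylarene F1.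
   - Cross-metathesis with (R)-but-3-en-2-ol (second-generation Grubbs catalyst, CH2Cl2, 40 °C) should give the (R,E)-allylic alcohol F2.
   - Esterification with acid 2 (DCC, DMAP) gives ester F3.
   - LiN(i-Pr)2 and Me3SiCl in THF at −78 °C should give the E silyl ketene acetal F4.
   - On warming, F4 should rearrange through a chair with the carbinol methyl equatorial to the anti acid F5, so that C8 and C8' are set together by 1,3-chirality transfer.
   - LiAlH4 reduces F5 to alcohol F6.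
   - Cleavage of the propenyl group (OsO4 cat., NaIO4, 2,6-lutidine, dioxane/H2O) gives hydroxy aldehyde F7, and NaBH4 then gives diol 20.

2. Step 7. The arylmagnesium may add to the ester carbonyl of the glycidate instead of opening the epoxide, or be lost to copper-mediated homocoupling. The fallback sets out from 13 through its Grignard reagent 15 and returns at 16; it avoids an ester-bearing electrophile.
   - Formylation of 15 with DMF gives aldehyde F8.
   - Horner–Wadsworth–Emmons reaction with methyl 2-acetoxy-2-(dimethoxyphosphoryl)acetate (LiCl, DBU, MeCN) gives the Z enol acetate F9.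
   - Hydrogenation with [Rh(cod)((R,R)-Et-DuPhos)]BF4 (H2, MeOH) should give the (R)-acetate F10 and leave the benzyl ethers intact.
   - K2CO3 in MeOH at 0 °C removes the acetyl group to give 16.

3. Step 5. Facial selectivity may be poor if the weakly basic aryloxy oxygen does not hold the magnesium chelate, since the Felkin–Anh pathway leads to the erythro epimer; the α-aryloxy aldehyde may also epimerise. The fallback sets out from 8 and returns at 12; it sets the carbinol center by reagent-controlled reduction.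
   - Ester 8 is converted into the Weinreb amide F11 (MeNHOMe·HCl, i-PrMgCl, THF, −20 °C).
   - Grignard reagent 11 adds once to give ketone F12.
   - Transfer hydrogenation with RuCl[(R,R)-TsDPEN](p-cymene) in HCO2H/Et3N should place hydride on the face that makes C7'' S and give 12.

**Further compounds**
F1 | step 9 | 1,3-dimethoxy-5-(prop-2-en-1-yl)-2-(SC-oxy)benzene | C=CCc1cc(OC)c(O[C@@H](C)[C@@H](O[Si](C)(C)C(C)(C)C)c2ccc(OCc3ccccc3)c(OC)c2)c(OC)c1
F2 | step 9 | (2R,3E)-5-[3,5-dimethoxy-4-(SC-oxy)phenyl]pent-3-en-2-ol | C[C@@H](O)/C=C/Cc1cc(OC)c(O[C@@H](C)[C@@H](O[Si](C)(C)C(C)(C)C)c2ccc(OCc3ccccc3)c(OC)c2)c(OC)c1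
F3 | step 9 | (2R,3E)-5-[3,5-dimethoxy-4-(SC-oxy)phenyl]pent-3-en-2-yl 3-[4-(benzyloxy)-3-methoxyphenyl]propanoate | COc1cc(CCC(=O)O[C@H](C)/C=C/Cc2cc(OC)c(O[C@@H](C)[C@@H](O[Si](C)(C)C(C)(C)C)c3ccc(OCc4ccccc4)c(OC)c3)c(OC)c2)ccc1OCc1ccccc1
F4 | step 9 | E trimethylsilyl ketene acetal of ester F3 | COc1cc(C/C=C(/O[Si](C)(C)C)O[C@H](C)/C=C/Cc2cc(OC)c(O[C@@H](C)[C@@H](O[Si](C)(C)C(C)(C)C)c3ccc(OCc4ccccc4)c(OC)c3)c(OC)c2)ccc1OCc1ccccc1
F5 | step 9 | (2S,3S,4E)-2-{[4-(benzyloxy)-3-methoxyphenyl]methyl}-3-{[3,5-dimethoxy-4-(SC-oxy)phenyl]methyl}hex-4-enoic acid | COc1cc(C[C@H](C(=O)O)[C@H](/C=C/C)Cc2cc(OC)c(O[C@@H](C)[C@@H](O[Si](C)(C)C(C)(C)C)c3ccc(OCc4ccccc4)c(OC)c3)c(OC)c2)ccc1OCc1ccccc1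
F6 | step 9 | (2S,3S,4E)-2-{[4-(benzyloxy)-3-methoxyphenyl]methyl}-3-{[3,5-dimethoxy-4-(SC-oxy)phenyl]methyl}hex-4-en-1-ol | COc1cc(C[C@H](CO)[C@H](/C=C/C)Cc2cc(OC)c(O[C@@H](C)[C@@H](O[Si](C)(C)C(C)(C)C)c3ccc(OCc4ccccc4)c(OC)c3)c(OC)c2)ccc1OCc1ccccc1
F7 | step 9 | (2R,3S)-4-[4-(benzyloxy)-3-methoxyphenyl]-2-{[3,5-dimethoxy-4-(SC-oxy)phenyl]methyl}-3-(hydroxymethyl)butanal | COc1cc(C[C@H](CO)[C@H](C=O)Cc2cc(OC)c(O[C@@H](C)[C@@H](O[Si](C)(C)C(C)(C)C)c3ccc(OCc4ccccc4)c(OC)c3)c(OC)c2)ccc1OCc1ccccc1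
F8 | step 7 | 3,5-dimethoxy-4-(SC-oxy)benzaldehyde | O=Cc1cc(OC)c(O[C@@H](C)[C@@H](O[Si](C)(C)C(C)(C)C)c2ccc(OCc3ccccc3)c(OC)c2)c(OC)c1
F9 | step 7 | methyl (2Z)-2-acetoxy-3-[3,5-dimethoxy-4-(SC-oxy)phenyl]prop-2-enoate | COC(=O)/C(OC(C)=O)=C/c1cc(OC)c(O[C@@H](C)[C@@H](O[Si](C)(C)C(C)(C)C)c2ccc(OCc3ccccc3)c(OC)c2)c(OC)c1
F10 | step 7 | methyl (2R)-2-acetoxy-3-[3,5-dimethoxy-4-(SC-oxy)phenyl]propanoate | COC(=O)[C@H](OC(C)=O)Cc1cc(OC)c(O[C@@H](C)[C@@H](O[Si](C)(C)C(C)(C)C)c2ccc(OCc3ccccc3)c(OC)c2)c(OC)c1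
F11 | step 5 | (2S)-2-(4-bromo-2,6-dimethoxyphenoxy)-N-methoxy-N-methylpropanamide | C[C@H](Oc1c(OC)cc(Br)cc1OC)C(=O)N(C)OC
F12 | step 5 | (2S)-1-[4-(benzyloxy)-3-methoxyphenyl]-2-(4-bromo-2,6-dimethoxyphenoxy)propan-1-one | C[C@H](Oc1c(OC)cc(Br)cc1OC)C(=O)c1ccc(OCc2ccccc2)c(OC)c1
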